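The benzene ring carries the two-carbon chain at C1 next to bromine at C2, with a second bromine at C3 and oxygens at C4 and C5. The route cuts the C1–C(chain) and C2–Br bonds together: a copper-catalysed bromoalkynylation adds a silyl alkyne carbon to C1 and bromine to C2 across a C1–C2 aryne, whose C3 bromine fixes the orientation. The aryne precursor is 2-bromo-3,4-dimethoxy-6-(trimethylsilyl)phenyl triflate, made from 2-bromoisovanillin by way of an ortho-iodophenol and a retro-Brook silyl shift. After the key step the alkyne is turned into the 2-arylethanol, the methyl ethers are removed and the primary alcohol alone is sulfated.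

Key step: step 5

Remark: ring atoms are numbered as in the target (C1 chain, C2 and C3 bromine, C4 and C5 oxygen, C6 hydrogen). The target is drawn as the free hydrogen sulfate, so the last step ends with proton exchange; the acid would best be kept cold or stored as its sodium salt.

Step 1
Reactants: 1 2-bromo-3-hydroxy-4-methoxybenzaldehyde (2-bromoisovanillin)
Product: 2 2-bromo-3,4-dimethoxybenzaldehyde
Conditions: MeI, K2CO3, DMF, rt
Reagents that add atoms: iodomethane, CI
Why: Williamson ether synthesis, in which the phenoxide of the acidic ortho-bromophenol attacks iodomethane by SN2 displacement while the aldehyde is inert to carbonate.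

Step 2
Reactants: 2 2-bromo-3,4-dimethoxybenzaldehyde
Product: 4 2-bromo-3,4-dimethoxyphenol, via aryl formate 3 (not isolated)
Conditions: mCPBA, CH2Cl2, 0 °C to rt; then Et3N (cat.), MeOH, rt
Reagents that add atoms: 3-chloroperoxybenzoic acid (mCPBA), O=C(OO)c1cccc(Cl)c1
Why: Baeyer–Villiger oxidation of the Dakin type, in which the electron-rich aryl group (para-methoxy) migrates in preference to hydride and the resulting aryl formate is cleaved by base-catalysed methanolysis in the same flask.

Step 3
Reactants: 4 2-bromo-3,4-dimethoxyphenol
Product: 5 2-bromo-6-iodo-3,4-dimethoxyphenol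
Conditions: NIS, TsOH·H2O (cat.), MeCN, 0 °C to rt
Reagents that add atoms: N-iodosuccinimide, O=C1CCC(=O)N1I
Why: Electrophilic aromatic iodination, which should go to the one free position ortho to the hydroxyl group (also para to a methoxy group), since the other free position is activated by a single methoxy group only.

Step 4
Reactants: 5 2-bromo-6-iodo-3,4-dimethoxyphenol
Product: 9 2-bromo-3,4-dimethoxy-6-(trimethylsilyl)phenyl trifluoromethanesulfonate, via aryl trimethylsilyl ether 6 (not isolated), via aryllithium 7 (not isolated), via lithium silylphenoxide 8 (not isolated)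
Conditions: HMDS, THF, 70 °C, then evaporation; n-BuLi (1.05 equiv), THF, –100 to –80 °C; Tf2O, –100 to –80 °C
Reagents that add atoms: hexamethyldisilazane, C[Si](C)(C)N[Si](C)(C)C; trifluoromethanesulfonic anhydride, O=S(=O)(OS(=O)(=O)C(F)(F)F)C(F)(F)F
Why: O-silylation followed by iodine–lithium exchange (much faster than bromine–lithium exchange at –100 °C) gives an ortho-lithio aryl silyl ether that undergoes the 1,3 O-to-C silyl shift (retro-Brook rearrangement), and the lithium phenoxide so formed is triflated in the same flask.

Step 5
Reactants: 9 2-bromo-3,4-dimethoxy-6-(trimethylsilyl)phenyl trifluoromethanesulfonate; 10 (bromoethynyl)triisopropylsilane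
Product: 13 [(2,3-dibromo-4,5-dimethoxyphenyl)ethynyl]triisopropylsilane, via aryne 11 (not isolated), via arylcopper 12 (not isolated)
Conditions: 10 (2 equiv), CuBr (10 mol %), KF, 18-crown-6, DME, rt
Reagents that add atoms: none
Why: Fluoride removes the trimethylsilyl group of 9 and triflate leaves from the neighbouring carbon, which gives aryne 11 with its strained bond between C1 and C2. The copper acetylide formed from 10 and CuBr adds across that bond, carbon to C1 and copper to C2 (carbocupration), and arylcopper 12 then takes bromine from a further molecule of 10, which releases 13 and regenerates the acetylide, so both new bonds form in one catalytic cycle. The closest known reaction type is the copper-catalysed bromoalkynylation of arynes with 1-bromoalkynes. No ring is closed and no stereocentre is made. The step needs regioselectivity across the unsymmetrical aryne, and the C3 bromine secures it: its inductive pull distorts the aryne so that C1, the carbon distal to it, is the more electrophilic end and negative charge building up at C2 is stabilised, which sends the acetylide carbon to C1 and the metal, then bromine, to C2. It also needs chemoselectivity, which rests on the inertness of aryl C–Br bonds to ligand-free monovalent copper at room temperature and on the resistance of the triisopropylsilyl group to KF.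

Step 6
Reactants: 13 [(2,3-dibromo-4,5-dimethoxyphenyl)ethynyl]triisopropylsilane
Product: 14 2,3-dibromo-1-ethynyl-4,5-dimethoxybenzene
Conditions: TBAF, wet THF, 0 °C
Reagents that add atoms: none
Why: Fluoride-induced protodesilylation of the alkynylsilane, in which fluoride attacks silicon and the acetylide is protonated, while aryl bromides and methyl ethers are untouched.

Step 7
Reactants: 14 2,3-dibromo-1-ethynyl-4,5-dimethoxybenzene
Product: 17 2-(2,3-dibromo-4,5-dimethoxyphenyl)ethan-1-ol, via alkenylborane 15 (not isolated), via arylacetaldehyde 16 (not isolated)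
Conditions: Cy2BH (from BH3·SMe2 and cyclohexene), THF, 0 °C to rt; H2O2, pH 7 phosphate buffer, 0 °C; then NaBH4, EtOH, 0 °C
Reagents that add atoms: hydrogen peroxide, OO
Why: Brown hydroboration–oxidation, in which the bulky dialkylborane adds syn with boron on the terminal carbon and oxidation of the alkenyl C–B bond gives the enol and hence the arylacetaldehyde, which NaBH4 reduces at once so that the enolisable aldehyde need not be handled.

Step 8
Reactants: 17 2-(2,3-dibromo-4,5-dimethoxyphenyl)ethan-1-ol
Product: 18 2-(2,3-dibromo-4,5-dimethoxyphenyl)ethyl acetate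
Conditions: Ac2O, pyridine, DMAP (cat.), CH2Cl2, rt
Reagents that add atoms: acetic anhydride, CC(=O)OC(C)=O
Why: DMAP-catalysed O-acylation of the primary alcohol, done so that BBr3 in the next step does not meet a free alcohol, whose alkoxydibromoborane could collapse to the alkyl bromide.

Step 9
Reactants: 18 2-(2,3-dibromo-4,5-dimethoxyphenyl)ethyl acetate
Product: 20 3,4-dibromo-5-(2-hydroxyethyl)benzene-1,2-diol, via catechol acetate 19 (not isolated)
Conditions: BBr3 (4 equiv), CH2Cl2, –78 to 0 °C; then MeOH, 40 °C
Reagents that add atoms: none
Why: BBr3 ether cleavage, in which boron binds each methoxy oxygen and bromide removes the methyl group by SN2 attack while the ester survives at or below 0 °C, followed by HBr-catalysed transesterification of the primary acetate on quenching with methanol.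

Step 10
Reactants: 20 3,4-dibromo-5-(2-hydroxyethyl)benzene-1,2-diol
Product: 21 2-(2,3-dibromo-4,5-dihydroxyphenyl)ethyl hydrogen sulfate
Conditions: SO3·pyridine (1.1 equiv), DMF, 0 °C; then cation-exchange resin (H+ form), H2O, 0 °C
Reagents that add atoms: sulfur trioxide–pyridine complex, [O-]S(=O)(=O)[n+]1ccccc1
Why: O-sulfation with a sulfur trioxide–amine complex, which should stop at the primary aliphatic alcohol because it is a far better nucleophile than the two un-ionised phenols, each deactivated by an ortho or para bromine, when about one equivalent of reagent is used at 0 °C without added base.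

Compound list
1 | 2-bromo-3-hydroxy-4-methoxybenzaldehyde (2-bromoisovanillin) | COc1ccc(C=O)c(Br)c1O | starting material
2 | 2-bromo-3,4-dimethoxybenzaldehyde | COc1ccc(C=O)c(Br)c1OC | intermediate
3 | 2-bromo-3,4-dimethoxyphenyl formate | COc1ccc(OC=O)c(Br)c1OC | intermediate
4 | 2-bromo-3,4-dimethoxyphenol | COc1ccc(O)c(Br)c1OC | intermediate
5 | 2-bromo-6-iodo-3,4-dimethoxyphenol | COc1cc(I)c(O)c(Br)c1OC | intermediate
6 | (2-bromo-6-iodo-3,4-dimethoxyphenoxy)trimethylsilane | COc1cc(I)c(O[Si](C)(C)C)c(Br)c1OC | intermediate
7 | [3-bromo-4,5-dimethoxy-2-(trimethylsilyloxy)phenyl]lithium | [Li]c1cc(OC)c(OC)c(Br)c1O[Si](C)(C)C | intermediate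
8 | lithium 2-bromo-3,4-dimethoxy-6-(trimethylsilyl)phenoxide | [Li+].[O-]c1c(Br)c(OC)c(OC)cc1[Si](C)(C)C | intermediate
9 | 2-bromo-3,4-dimethoxy-6-(trimethylsilyl)phenyl trifluoromethanesulfonate | COc1cc([Si](C)(C)C)c(OS(=O)(=O)C(F)(F)F)c(Br)c1OC | intermediate
10 | (bromoethynyl)triisopropylsilane | BrC#C[Si](C(C)C)(C(C)C)C(C)C | starting material
11 | 3-bromo-4,5-dimethoxy-1,2-didehydrobenzene (aryne) | COC1=CC#CC(Br)=C1OC | intermediate
12 | {2-bromo-3,4-dimethoxy-6-[(triisopropylsilyl)ethynyl]phenyl}copper | COc1cc(C#C[Si](C(C)C)(C(C)C)C(C)C)c([Cu])c(Br)c1OC | intermediate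
13 | [(2,3-dibromo-4,5-dimethoxyphenyl)ethynyl]triisopropylsilane | COc1cc(C#C[Si](C(C)C)(C(C)C)C(C)C)c(Br)c(Br)c1OC | intermediate
14 | 2,3-dibromo-1-ethynyl-4,5-dimethoxybenzene | COc1cc(C#C)c(Br)c(Br)c1OC | intermediate
15 | dicyclohexyl[(E)-2-(2,3-dibromo-4,5-dimethoxyphenyl)ethenyl]borane | COc1cc(/C=C/B(C2CCCCC2)C2CCCCC2)c(Br)c(Br)c1OC | intermediate
16 | 2-(2,3-dibromo-4,5-dimethoxyphenyl)acetaldehyde | COc1cc(CC=O)c(Br)c(Br)c1OC | intermediate
17 | 2-(2,3-dibromo-4,5-dimethoxyphenyl)ethan-1-ol | COc1cc(CCO)c(Br)c(Br)c1OC | intermediate
18 | 2-(2,3-dibromo-4,5-dimethoxyphenyl)ethyl acetate | COc1cc(CCOC(C)=O)c(Br)c(Br)c1OC | intermediate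
19 | 2-(2,3-dibromo-4,5-dihydroxyphenyl)ethyl acetate | CC(=O)OCCc1cc(O)c(O)c(Br)c1Br | intermediate
20 | 3,4-dibromo-5-(2-hydroxyethyl)benzene-1,2-diol | OCCc1cc(O)c(O)c(Br)c1Br | intermediate
21 | 2-(2,3-dibromo-4,5-dihydroxyphenyl)ethyl hydrogen sulfate | O=S(=O)(O)OCCc1cc(O)c(O)c(Br)c1Br | target

Total step count: 10.
Longest linear sequence: 10 steps (1 to 21); 10 is bought and enters in step 5.

Steps most likely to fail

Risk 1 (step 5, key step). Transfer of bromine from 10 to the crowded arylcopper 12 may be slower than its protonation or than oligomerisation of aryne 11, so that turnover stalls or hydro-alkynylated material dominates. The fallback sets out from 9 and forms the two bonds in separate operations. Aryne 11, generated with CsF in MeCN/toluene, would be trapped with ethynyltriisopropylsilane under CuI catalysis (copper-catalysed hydroalkynylation of arynes), with arylcopper 12 now protonated by the terminal alkyne. This should give [(3-bromo-4,5-dimethoxyphenyl)ethynyl]triisopropylsilane F1. Electrophilic bromination of F1 with NBS in MeCN should then enter at C2, the position para to the C5 methoxy group, and the route is rejoined at 13.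

Risk 2 (step 10). Sulfation may not stop at the primary alcohol, and a phenol may be sulfated as well. The fallback replaces reagent control by protecting-group control and sets out from 20. Under aqueous alkaline acylation (Ac2O, aq. NaOH, 0 °C) only the phenoxides react, which should give 3,4-dibromo-5-(2-hydroxyethyl)-1,2-phenylene diacetate F2. Sulfation of its one free hydroxyl group with SO3·pyridine in DMF should give 2-[4,5-bis(acetyloxy)-2,3-dibromophenyl]ethyl hydrogen sulfate F3. Removal of the aryl acetates with K2CO3 in MeOH, to which the alkyl sulfate is inert, followed by proton exchange, rejoins the route at 21.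

Risk 3 (step 4). Bromine–lithium exchange at the carbon flanked by two oxygens, or halogen scrambling between aryllithium and aryl halide, may compete with the intended iodine–lithium exchange before the silyl group has migrated. The fallback uses directed ortho-metalation in place of halogen–metal exchange and sets out from 4. Carbamoylation (Et2NCOCl, K2CO3, MeCN, reflux) should give 2-bromo-3,4-dimethoxyphenyl N,N-diethylcarbamate F4. Deprotonation ortho to the carbamate with lithium 2,2,6,6-tetramethylpiperidide (LiTMP) in the presence of TMSCl (THF, –78 °C) would form [3-bromo-2-(diethylcarbamoyloxy)-4,5-dimethoxyphenyl]lithium F5, which is silylated as it forms; a lithium amide does not exchange with the aryl bromide. This should give 2-bromo-3,4-dimethoxy-6-(trimethylsilyl)phenyl N,N-diethylcarbamate F6. Reductive cleavage of the carbamate with LiAlH4 in THF (0 °C to rt) should give 2-bromo-3,4-dimethoxy-6-(trimethylsilyl)phenol F7, and triflation with Tf2O and pyridine in CH2Cl2 rejoins the route at 9.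

Further compounds
F1 | step 5 | [(3-bromo-4,5-dimethoxyphenyl)ethynyl]triisopropylsilane | COc1cc(C#C[Si](C(C)C)(C(C)C)C(C)C)cc(Br)c1OC
F2 | step 10 | 3,4-dibromo-5-(2-hydroxyethyl)-1,2-phenylene diacetate | CC(=O)Oc1cc(CCO)c(Br)c(Br)c1OC(C)=O
F3 | step 10 | 2-[4,5-bis(acetyloxy)-2,3-dibromophenyl]ethyl hydrogen sulfate | CC(=O)Oc1cc(CCOS(=O)(=O)O)c(Br)c(Br)c1OC(C)=O
F4 | step 4 | 2-bromo-3,4-dimethoxyphenyl N,N-diethylcarbamate | CCN(CC)C(=O)Oc1ccc(OC)c(OC)c1Br
F5 | step 4 | [3-bromo-2-(diethylcarbamoyloxy)-4,5-dimethoxyphenyl]lithium | CCN(CC)C(=O)Oc1c(Br)c(OC)c(OC)cc1[Li]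
F6 | step 4 | 2-bromo-3,4-dimethoxy-6-(trimethylsilyl)phenyl N,N-diethylcarbamate | CCN(CC)C(=O)Oc1c(Br)c(OC)c(OC)cc1[Si](C)(C)C
F7 | step 4 | 2-bromo-3,4-dimethoxy-6-(trimethylsilyl)phenol | COc1cc([Si](C)(C)C)c(O)c(Br)c1OC
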